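Ring A (C1–C8–C7–C6–C5–C9) minus C1 and C8 is a four-membered ketone, C9–C5–C6–C7, so the bicyclo[3.3.1]nonane is disconnected at C9–C1 and C7–C8. In one operation a rhodium catalyst opens the C9–C7 bond of a 2-acylcyclobutanone and inserts the tethered 1,1-disubstituted alkene C1=C8, which closes ring B (C1–C2–C3–C4–C5–C9) and ring A together and creates the C1 bridgehead. The precursor is a 3,3-dimethyl-2,4-diprenylcyclobutanone whose quaternary C5 carries, through the C4 ketone, a methoxy dienone ending in the geranylated alkene; C5 and C7 come from an auxiliary-derived, twofold-symmetric trans ketone. C3 aroylation and deprotection complete the target.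

Key step: step 11

Remark: atom labels C1–C9 follow the bicyclo[3.3.1]nonane numbering of the target (C1 geranyl bridgehead, C5 prenyl bridgehead, C9 bridging ketone); the target is drawn as its C2 enol, which equilibrates with the C4 enol.
Assumption: the SAMP azaenolate of the cyclobutanone is alkylated with the same facial sense as SAMP azaenolates of other cyclic ketones, which leads to the (2R,4R) ketone 7; if the opposite sense were found, the enantiomeric auxiliary RAMP would be used.

Step 1
Reactants: 1 3,3-dimethylcyclobutan-1-one; 2 (S)-1-amino-2-(methoxymethyl)pyrrolidine (SAMP)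
Product: 3 (S)-N-(3,3-dimethylcyclobutylidene)-2-(methoxymethyl)pyrrolidin-1-amine
Conditions: 4 Å molecular sieves, CH2Cl2, rt
Reagents that add atoms: none
Why: Hydrazone condensation of an electrophilic strained ketone with the hydrazine is routine, creates no stereocentre and installs the auxiliary for the Enders SAMP hydrazone alkylations.

Step 2
Reactants: 3 SAMP hydrazone; 4 prenyl bromide (1-bromo-3-methylbut-2-ene)
Product: 5 (S)-N-[(1E,2R)-3,3-dimethyl-2-(3-methylbut-2-en-1-yl)cyclobutylidene]-2-(methoxymethyl)pyrrolidin-1-amine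
Conditions: LiN(i-Pr)2, THF, 0 °C; then 4, −100 °C → rt
Reagents that add atoms: none
Why: Enders SAMP hydrazone alkylation: the lithium azaenolate chelated by the methoxymethyl arm is alkylated by the allylic bromide on the face turned away from the pyrrolidine, which sets the new α-centre as R, and the hydrazone avoids the self-condensation of cyclobutanone enolates.

Step 3
Reactants: 5 mono-prenyl hydrazone; 4 prenyl bromide
Product: 6 (S)-N-[(2R,4R)-3,3-dimethyl-2,4-bis(3-methylbut-2-en-1-yl)cyclobutylidene]-2-(methoxymethyl)pyrrolidin-1-amine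
Conditions: LiN(i-Pr)2, THF, 0 °C; then 4, −100 °C → rt
Reagents that add atoms: none
Why: A second Enders alkylation at the unsubstituted α'-carbon proceeds under the same auxiliary control, reinforced by approach anti to the first prenyl group across the ring, so the second centre is also R and the trans twofold-symmetric skeleton results, any stereochemical error ending up in the separable meso isomer.

Step 4
Reactants: 6 bis-prenyl hydrazone
Product: 7 (2R,4R)-3,3-dimethyl-2,4-bis(3-methylbut-2-en-1-yl)cyclobutan-1-one (trans)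
Conditions: saturated aqueous oxalic acid, Et2O, rt
Reagents that add atoms: water, O
Why: Two-phase hydrazone hydrolysis with oxalic acid is mild enough to leave the two α-stereocentres and the trisubstituted alkenes untouched and returns the auxiliary.

Step 5
Reactants: 8 methyl acetoacetate; 9 geranyl bromide ((2E)-1-bromo-3,7-dimethylocta-2,6-diene)
Product: 10 methyl (6E)-7,11-dimethyl-3-oxododeca-6,10-dienoate
Conditions: NaH, THF, 0 °C; n-BuLi, 0 °C; then 9, 0 °C → rt; aq. NH4Cl
Reagents that add atoms: none
Why: γ-Alkylation of the acetoacetate dianion: the terminal carbanion is the more nucleophilic site and displaces the allylic bromide by SN2 with the E-alkene unchanged.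

Step 6
Reactants: 10 β-keto ester
Product: 11 methyl (2E,6E)-3-methoxy-7,11-dimethyldodeca-2,6,10-trienoate
Conditions: HC(OMe)3, cat. TsOH·H2O, MeOH, rt
Reagents that add atoms: trimethyl orthoformate, COC(OC)OC
Why: Acid-catalysed enol ether formation through the dimethyl ketal gives the thermodynamically preferred E-β-methoxy enoate, in which the ester is cis to C4 as needed for the next step.

Step 7
Reactants: 11 β-methoxy enoate; 12 formaldehyde
Product: 14 rac-5-[(2E)-3,7-dimethylocta-2,6-dien-1-yl]-4-methoxy-5,6-dihydro-2H-pyran-2-one, via δ-hydroxy ester 13 (not isolated)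
Conditions: LiN(i-Pr)2, THF, −78 °C; CH2O (gas, from cracked paraformaldehyde), −78 → 0 °C; aq. NH4Cl
Reagents that add atoms: none
Why: Vinylogous aldol addition followed by lactonisation: ester-directed γ-deprotonation gives a 3-methoxy dienolate that adds to aldehydes at its γ-carbon, and the alkoxide closes onto the cis ester to the dihydropyranone as in kavalactone syntheses; the new centre is racemic and is erased in step 8.

Step 8
Reactants: 14 dihydropyranone
Product: 15 (2E,6E)-3-methoxy-7,11-dimethyl-4-methylidenedodeca-2,6,10-trienoic acid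
Conditions: KN(SiMe3)2, THF, −78 → 0 °C; then cold 1 M HCl to pH 4
Reagents that add atoms: none
Why: E1cB ring opening of a 5,6-dihydro-2-pyranone (the parasorbic acid to sorbic acid type): γ-deprotonation expels the carboxylate from the ring CH2, which becomes the methylidene carbon C8, and the ring origin fixes the carboxyl group cis to C1 across the enol ether.

Step 9
Reactants: 15 dienoic acid
Product: 16 1-[(2E,6E)-3-methoxy-7,11-dimethyl-4-methylidenedodeca-2,6,10-trienoyl]-1H-benzotriazole
Conditions: 1H-benzotriazole, DCC, CH2Cl2, 0 °C → rt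
Reagents that add atoms: 1H-benzotriazole, c1ccc2[nH]nnc2c1
Why: Carbodiimide-mediated N-acylation of benzotriazole gives an isolable acyl donor under neutral conditions that spare the enol ether and the alkenes.

Step 10
Reactants: 7 (2R,4R)-ketone; 16 N-acylbenzotriazole
Product: 17 (2R,4R)-2-[(2E,6E)-3-methoxy-7,11-dimethyl-4-methylidenedodeca-2,6,10-trienoyl]-3,3-dimethyl-2,4-bis(3-methylbut-2-en-1-yl)cyclobutan-1-one (prenyl groups cis, acyl group trans to the C7 prenyl)
Conditions: LiN(i-Pr)2 (1.0 equiv), THF, −78 → −40 °C; then 16, −78 → −20 °C; aq. NH4Cl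
Reagents that add atoms: none
Why: Claisen-type C-acylation of a ketone lithium enolate by an N-acylbenzotriazole: the twofold-symmetric ketone gives the same enolate whichever α-proton is removed, attack at carbon is favoured because it relieves the strain of the cyclobutene-like enolate, and the donor approaches anti to the remaining prenyl group, which sets quaternary C5 as R with the two prenyl groups cis.

Step 11
Reactants: 17 2-acylcyclobutanone
Product: 18 (1R,5S,7S)-1-[(2E)-3,7-dimethylocta-2,6-dien-1-yl]-2-methoxy-6,6-dimethyl-5,7-bis(3-methylbut-2-en-1-yl)bicyclo[3.3.1]non-2-ene-4,9-dione (C7 prenyl exo)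
Conditions: [Rh(C2H4)2Cl]2 (5 mol %), P[3,5-(CF3)2C6H3]3 (20 mol %), 1,4-dioxane, 120 °C, argon
Reagents that add atoms: none
Why: Proposed new method: monovalent rhodium should add oxidatively to the less hindered C9–C7 bond of the strained ketone to give a five-membered acyl alkyl complex of trivalent rhodium, which the C4 carbonyl can chelate; the acyl carbon C9 then adds to C1 of the tethered 1,1-disubstituted alkene while the metal moves to C8, which has no β-hydrogen, and reductive elimination from the seven-membered rhodacycle joins C8 to C7 and frees the catalyst. The closest known reaction type is the rhodium-catalysed cut-and-sew carboacylation of alkenes tethered to C3 of cyclobutanones, which gives bridged bicyclic ketones; a tether on a fully substituted α-carbon and a methoxy dienone as the alkene partner have not been shown. Ring B closes by 6-exo-trig migratory insertion (C9–C1) and ring A by C(sp3)–C(sp3) reductive elimination (C7–C8), a formal (4+2) annulation driven by release of the four-ring strain. C1 is the only new stereocentre and is dictated by the bridge, since the three-atom tether on C5 can deliver the alkene to one face of the acyl–rhodium unit only, and C7 is carried over with retention because both metal steps at C7 are concerted. The step needs insertion into C9–C7 and not into C9–C5, which the quaternary C5 next to the gem-dimethyl carbon should enforce, and alkene insertion faster than CO extrusion or β-hydride loss from the C7 side chain, which the electron-poor phosphine and the cis enol ether geometry (C1 held next to C9) are chosen to favour.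

Step 12
Reactants: 19 3,4-dihydroxybenzoic acid
Product: 20 tert-butyldimethylsilyl 3,4-bis(tert-butyldimethylsilyloxy)benzoate
Conditions: TBSCl, imidazole, DMF, rt
Reagents that add atoms: tert-butyldimethylsilyl chloride, CC(C)(C)[Si](C)(C)Cl
Why: Exhaustive silylation of the two phenols and the carboxylic acid with the silyl chloride and imidazole is routine.

Step 13
Reactants: 20 tris-silyl compound
Product: 21 3,4-bis(tert-butyldimethylsilyloxy)benzoyl chloride
Conditions: (COCl)2, cat. DMF, CH2Cl2, 0 °C → rt
Reagents that add atoms: oxalyl chloride, O=C(Cl)C(=O)Cl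
Why: Silyl esters are converted directly into acid chlorides by oxalyl chloride and catalytic DMF (Vilsmeier-type activation) under neutral conditions that keep the aryl silyl ethers.

Step 14
Reactants: 18 O-methyl core; 21 aroyl chloride
Product: 22 (1R,5R,7S)-3-[3,4-bis(tert-butyldimethylsilyloxy)benzoyl]-1-[(2E)-3,7-dimethylocta-2,6-dien-1-yl]-2-methoxy-6,6-dimethyl-5,7-bis(3-methylbut-2-en-1-yl)bicyclo[3.3.1]non-2-ene-4,9-dione
Conditions: lithium 2,2,6,6-tetramethylpiperidide, THF, −78 °C; then 21, −78 → −40 °C
Reagents that add atoms: none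
Why: Vinylic lithiation at C3, the only acidic C–H now that both bridgeheads are quaternary, and acylation of the vinyllithium by the aroyl chloride is the established way to place the C3 acyl group on vinylogous esters of this bicyclic class; no stereocentre is touched.

Step 15
Reactants: 22 aroylated methyl ether
Product: 24 (1R,5R,7S)-3-(3,4-dihydroxybenzoyl)-1-[(2E)-3,7-dimethylocta-2,6-dien-1-yl]-2-hydroxy-6,6-dimethyl-5,7-bis(3-methylbut-2-en-1-yl)bicyclo[3.3.1]non-2-ene-4,9-dione, via bis-silyl triketone 23 (not isolated)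
Conditions: LiCl, DMSO, 120 °C; then Bu4NF, AcOH, THF, 0 °C
Reagents that add atoms: none
Why: Krapcho-type SN2 demethylation by chloride, made easy because the triketone enolate is a good leaving group, and fluoride cleavage of the aryl silyl ethers buffered by acetic acid free the enolised triketone and the catechol without acid that could cyclise the enol onto a prenyl group.

Compound list
1 | 3,3-dimethylcyclobutan-1-one | CC1(C)CC(=O)C1 | starting material
2 | (S)-1-amino-2-(methoxymethyl)pyrrolidine (SAMP) | COC[C@@H]1CCCN1N | starting material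
3 | (S)-N-(3,3-dimethylcyclobutylidene)-2-(methoxymethyl)pyrrolidin-1-amine | COC[C@@H]1CCCN1N=C1CC(C)(C)C1 | intermediate
4 | prenyl bromide | CC(C)=CCBr | starting material
5 | (S)-N-[(1E,2R)-3,3-dimethyl-2-(3-methylbut-2-en-1-yl)cyclobutylidene]-2-(methoxymethyl)pyrrolidin-1-amine | COC[C@@H]1CCCN1/N=C2\CC(C)(C)[C@H]2CC=C(C)C | intermediate
6 | (S)-N-[(2R,4R)-3,3-dimethyl-2,4-bis(3-methylbut-2-en-1-yl)cyclobutylidene]-2-(methoxymethyl)pyrrolidin-1-amine | COC[C@@H]1CCCN1N=C1[C@H](CC=C(C)C)C(C)(C)[C@H]1CC=C(C)C | intermediate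
7 | (2R,4R)-3,3-dimethyl-2,4-bis(3-methylbut-2-en-1-yl)cyclobutan-1-one | O=C1[C@H](CC=C(C)C)C(C)(C)[C@H]1CC=C(C)C | intermediate
8 | methyl acetoacetate | COC(=O)CC(C)=O | starting material
9 | geranyl bromide | CC(C)=CCC/C(C)=C/CBr | starting material
10 | methyl (6E)-7,11-dimethyl-3-oxododeca-6,10-dienoate | COC(=O)CC(=O)CC/C=C(\C)CCC=C(C)C | intermediate
11 | methyl (2E,6E)-3-methoxy-7,11-dimethyldodeca-2,6,10-trienoate | COC(=O)/C=C(OC)\CC/C=C(\C)CCC=C(C)C | intermediate
12 | formaldehyde | C=O | starting material
13 | methyl (2E,6E)-4-(hydroxymethyl)-3-methoxy-7,11-dimethyldodeca-2,6,10-trienoate (racemic, present as its lithium alkoxide) | COC(=O)/C=C(OC)\C(CO)C/C=C(\C)CCC=C(C)C | intermediate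
14 | rac-5-[(2E)-3,7-dimethylocta-2,6-dien-1-yl]-4-methoxy-5,6-dihydro-2H-pyran-2-one | COC1=CC(=O)OCC1C/C=C(\C)CCC=C(C)C | intermediate
15 | (2E,6E)-3-methoxy-7,11-dimethyl-4-methylidenedodeca-2,6,10-trienoic acid | OC(=O)/C=C(OC)\C(=C)C/C=C(\C)CCC=C(C)C | intermediate
16 | 1-[(2E,6E)-3-methoxy-7,11-dimethyl-4-methylidenedodeca-2,6,10-trienoyl]-1H-benzotriazole | O=C(/C=C(OC)\C(=C)C/C=C(\C)CCC=C(C)C)n1nnc2ccccc12 | intermediate
17 | (2R,4R)-2-[(2E,6E)-3-methoxy-7,11-dimethyl-4-methylidenedodeca-2,6,10-trienoyl]-3,3-dimethyl-2,4-bis(3-methylbut-2-en-1-yl)cyclobutan-1-one | O=C1[C@H](CC=C(C)C)C(C)(C)[C@@]1(CC=C(C)C)C(=O)/C=C(OC)\C(=C)C/C=C(\C)CCC=C(C)C | intermediate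
18 | (1R,5S,7S)-1-[(2E)-3,7-dimethylocta-2,6-dien-1-yl]-2-methoxy-6,6-dimethyl-5,7-bis(3-methylbut-2-en-1-yl)bicyclo[3.3.1]non-2-ene-4,9-dione | CC(C)=CCC/C(C)=C/C[C@@]12C[C@H](CC=C(C)C)C(C)(C)[C@@](CC=C(C)C)(C(=O)C=C1OC)C2=O | intermediate
19 | 3,4-dihydroxybenzoic acid | OC(=O)c1ccc(O)c(O)c1 | starting material
20 | tert-butyldimethylsilyl 3,4-bis(tert-butyldimethylsilyloxy)benzoate | CC(C)(C)[Si](C)(C)OC(=O)c1ccc(O[Si](C)(C)C(C)(C)C)c(O[Si](C)(C)C(C)(C)C)c1 | intermediate
21 | 3,4-bis(tert-butyldimethylsilyloxy)benzoyl chloride | ClC(=O)c1ccc(O[Si](C)(C)C(C)(C)C)c(O[Si](C)(C)C(C)(C)C)c1 | intermediate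
22 | (1R,5R,7S)-3-[3,4-bis(tert-butyldimethylsilyloxy)benzoyl]-1-[(2E)-3,7-dimethylocta-2,6-dien-1-yl]-2-methoxy-6,6-dimethyl-5,7-bis(3-methylbut-2-en-1-yl)bicyclo[3.3.1]non-2-ene-4,9-dione | CC(C)=CCC/C(C)=C/C[C@@]12C[C@H](CC=C(C)C)C(C)(C)[C@@](CC=C(C)C)(C(=O)C(C(=O)c3ccc(O[Si](C)(C)C(C)(C)C)c(O[Si](C)(C)C(C)(C)C)c3)=C1OC)C2=O | intermediate
23 | (1R,5R,7S)-3-[3,4-bis(tert-butyldimethylsilyloxy)benzoyl]-1-[(2E)-3,7-dimethylocta-2,6-dien-1-yl]-2-hydroxy-6,6-dimethyl-5,7-bis(3-methylbut-2-en-1-yl)bicyclo[3.3.1]non-2-ene-4,9-dione | CC(C)=CCC/C(C)=C/C[C@@]12C[C@H](CC=C(C)C)C(C)(C)[C@@](CC=C(C)C)(C(=O)C(C(=O)c3ccc(O[Si](C)(C)C(C)(C)C)c(O[Si](C)(C)C(C)(C)C)c3)=C1O)C2=O | intermediate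
24 | (1R,5R,7S)-3-(3,4-dihydroxybenzoyl)-1-[(2E)-3,7-dimethylocta-2,6-dien-1-yl]-2-hydroxy-6,6-dimethyl-5,7-bis(3-methylbut-2-en-1-yl)bicyclo[3.3.1]non-2-ene-4,9-dione | CC(C)=CCC/C(C)=C/C[C@@]12C[C@H](CC=C(C)C)C(C)(C)[C@@](CC=C(C)C)(C(=O)C(C(=O)c3ccc(O)c(O)c3)=C1O)C2=O | target

Total step count: 15. Longest linear sequence: 9 steps (steps 5, 6, 7, 8, 9, 10, 11, 14 and 15, from methyl acetoacetate).

Steps most likely to fail

Step 11 (proposed new method). Oxidative addition may not take place at the congested ketone, or the rhodacycle may extrude CO, lose a β-hydride at C7 or form at the C9–C5 bond; thermal valence isomerisation of the cis dienone may also compete. The fallback uses known chemistry and builds the bicycle by an Effenberger cyclization. It sets out from prenyl bromide 4 and geranyl bromide 9 and returns to the route at 18. Commercial 3-ethoxycyclohex-2-en-1-one is deprotonated with LiN(i-Pr)2 and alkylated with 4 to give 3-ethoxy-6-(3-methylbut-2-en-1-yl)cyclohex-2-en-1-one F1. Addition of MeLi and acidic hydrolysis (Stork–Danheiser transposition) give 3-methyl-4-(3-methylbut-2-en-1-yl)cyclohex-2-en-1-one F2. Conjugate addition of Me2CuLi and trapping of the enolate with 4 give 3,3-dimethyl-2,4-bis(3-methylbut-2-en-1-yl)cyclohexan-1-one F3. Kinetic deprotonation at the unhindered α-carbon and alkylation with 9 give 6-[(2E)-3,7-dimethylocta-2,6-dien-1-yl]-3,3-dimethyl-2,4-bis(3-methylbut-2-en-1-yl)cyclohexan-1-one F4, which LiN(i-Pr)2 and Me3SiCl convert into its trimethylsilyl enol ether F5. Malonyl dichloride followed by aqueous KOH should close the three-carbon bridge on the face opposite the C7 prenyl group and give the racemic 2-hydroxy-bicyclo[3.3.1]non-2-ene-4,9-dione F6, which is resolved by preparative chromatography on a chiral stationary phase. O-Methylation with trimethyl orthoformate and acid gives 18 together with its C4-methoxy regioisomer, from which 18 is separated before steps 14 and 15.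

Step 10. O-Acylation, or conjugate addition at the terminal methylene of the acyl donor, may outrun C-acylation at the congested enolate carbon, and facial selectivity across the four-membered ring may be incomplete. The fallback replaces the acyl transfer by an aldol addition and oxidation; it sets out from 16 and 7 and returns at 17. Acyl donor 16 reacts with N,O-dimethylhydroxylamine hydrochloride and Et3N to give the Weinreb amide (2E,6E)-N,3-dimethoxy-N,7,11-trimethyl-4-methylidenedodeca-2,6,10-trienamide F7. Reduction with i-Bu2AlH at −78 °C gives (2E,6E)-3-methoxy-7,11-dimethyl-4-methylidenedodeca-2,6,10-trienal F8. The lithium enolate of 7 adds to this small, purely 1,2-reactive electrophile at −78 °C, again anti to the remaining prenyl group, to give the β-hydroxy ketone (2S,4R)-2-[(2E,6E)-1-hydroxy-3-methoxy-7,11-dimethyl-4-methylidenedodeca-2,6,10-trienyl]-3,3-dimethyl-2,4-bis(3-methylbut-2-en-1-yl)cyclobutan-1-one F9 as a mixture of carbinol epimers. Oxidation with Dess–Martin periodinane buffered by NaHCO3 gives 17.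

Step 7. The dienolate may react at its α-carbon instead of the γ-carbon, formaldehyde may oligomerise, or lactonisation may stay incomplete. The fallback moves the hydroxymethylation to the β-keto ester stage, where γ-selectivity of the dianion is secure; it sets out from 10 and returns at 14. The dianion of 10 (NaH, then n-BuLi) adds to formaldehyde to give methyl (6E)-4-(hydroxymethyl)-7,11-dimethyl-3-oxododeca-6,10-dienoate F10. Aqueous NaOH followed by acidification lactonises it to 5-[(2E)-3,7-dimethylocta-2,6-dien-1-yl]oxane-2,4-dione F11. O-Methylation of this cyclic β-keto lactone with Me2SO4 and K2CO3 in acetone gives 14, the enol ether geometry again being fixed by the ring.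

Further compounds
F1 | step 11 | rac-3-ethoxy-6-(3-methylbut-2-en-1-yl)cyclohex-2-en-1-one | CCOC1=CC(=O)C(CC=C(C)C)CC1
F2 | step 11 | rac-3-methyl-4-(3-methylbut-2-en-1-yl)cyclohex-2-en-1-one | CC1=CC(=O)CCC1CC=C(C)C
F3 | step 11 | rac-3,3-dimethyl-2,4-bis(3-methylbut-2-en-1-yl)cyclohexan-1-one (diastereomer mixture) | O=C1CCC(CC=C(C)C)C(C)(C)C1CC=C(C)C
F4 | step 11 | rac-6-[(2E)-3,7-dimethylocta-2,6-dien-1-yl]-3,3-dimethyl-2,4-bis(3-methylbut-2-en-1-yl)cyclohexan-1-one (diastereomer mixture) | O=C1C(C/C=C(\C)CCC=C(C)C)CC(CC=C(C)C)C(C)(C)C1CC=C(C)C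
F5 | step 11 | trimethylsilyl enol ether of F4 (enol ether towards the geranyl-bearing carbon) | C[Si](C)(C)OC1=C(C/C=C(\C)CCC=C(C)C)CC(CC=C(C)C)C(C)(C)C1CC=C(C)C
F6 | step 11 | (1R,5S,7S)-1-[(2E)-3,7-dimethylocta-2,6-dien-1-yl]-2-hydroxy-6,6-dimethyl-5,7-bis(3-methylbut-2-en-1-yl)bicyclo[3.3.1]non-2-ene-4,9-dione (made as the racemate, then resolved) | CC(C)=CCC/C(C)=C/C[C@@]12C[C@H](CC=C(C)C)C(C)(C)[C@@](CC=C(C)C)(C(=O)C=C1O)C2=O
F7 | step 10 | (2E,6E)-N,3-dimethoxy-N,7,11-trimethyl-4-methylidenedodeca-2,6,10-trienamide | CON(C)C(=O)/C=C(OC)\C(=C)C/C=C(\C)CCC=C(C)C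
F8 | step 10 | (2E,6E)-3-methoxy-7,11-dimethyl-4-methylidenedodeca-2,6,10-trienal | O=C/C=C(OC)\C(=C)C/C=C(\C)CCC=C(C)C
F9 | step 10 | (2S,4R)-2-[(2E,6E)-1-hydroxy-3-methoxy-7,11-dimethyl-4-methylidenedodeca-2,6,10-trienyl]-3,3-dimethyl-2,4-bis(3-methylbut-2-en-1-yl)cyclobutan-1-one (carbinol epimers) | O=C1[C@H](CC=C(C)C)C(C)(C)[C@@]1(CC=C(C)C)C(O)/C=C(OC)\C(=C)C/C=C(\C)CCC=C(C)C
F10 | step 7 | rac-methyl (6E)-4-(hydroxymethyl)-7,11-dimethyl-3-oxododeca-6,10-dienoate | COC(=O)CC(=O)C(CO)C/C=C(\C)CCC=C(C)C
F11 | step 7 | rac-5-[(2E)-3,7-dimethylocta-2,6-dien-1-yl]oxane-2,4-dione | O=C1CC(=O)C(C/C=C(\C)CCC=C(C)C)CO1
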